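**Retrosynthetic overview**
1. Target ⇐ desilylation ⇐ oxepane diacetate ⇐ acetylative ring expansion (1,2-shift of the ring oxygen, both carbinol centres inverted) of an oxane that carries the tertiary carbinol; the six-membered ring is made first and then expanded to the only ring of the target.
2. Oxane ⇐ base-mediated 6-exo opening of a (2R,3R)-trisubstituted epoxide (Sharpless epoxidation) by the allylic CH2OH.
3. C1'–C2' bond ⇐ copper-catalysed coupling of the epoxy triflate with the side-chain Grignard reagent.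
4. C10 core ⇐ anti-carbomagnesiation of but-2-yne-1,4-diol with homoprenylmagnesium bromide (fixes the exocyclic E-alkene), then SeO2 oxidation of the E-methyl group.
5. Side chain ⇐ Brown (Z)-crotylboration of 4-methylpent-3-enal (sets C4' and C5'), then hydrozirconation–iodination.

Assumption: the target is read as 2-[(3E,6R,7S)-6-acetoxy-7-[(4R,5R)-5-hydroxy-4,8-dimethylnon-7-en-1-yl]-7-methyloxepan-3-ylidene]ethyl acetate (ring O1, C2–C7; side chain C1'–C9'), and the four starting materials are bought.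

**Step 1**
Reactants: 1 4-methylpent-3-en-1-ol
Product: 2 4-methylpent-3-enal
Conditions: Dess–Martin periodinane (1.2 equiv), NaHCO3, CH2Cl2, 0 °C; short silica plug, used at once as a cold solution
Reagents that add atoms: none
Why: Buffered Dess–Martin oxidation stops at the β,γ-unsaturated aldehyde without moving the alkene into conjugation; no stereocentre is formed.

**Step 2**
Reactants: 2 4-methylpent-3-enal; 3 (Z)-but-2-ene
Product: 7 (3R,4R)-3,7-dimethylocta-1,6-dien-4-ol, via (Z)-but-2-enylpotassium 4 (not isolated), via (Z)-crotyldiisopinocampheylborane 5 (not isolated), via borinate ester 6 (not isolated)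
Conditions: 3, n-BuLi, KOtBu, THF, −78 → −45 °C; (−)-Ipc2BOMe, −78 °C; BF3·OEt2; 2, −78 °C; NaOH, H2O2, 0 °C → rt
Reagents that add atoms: none
Why: Brown asymmetric crotylboration: the Z-crotyl group reacts through a closed chair transition state to give the syn pair, and the (+)-α-pinene-derived Ipc ligands direct attack to the Si face of the aldehyde, which sets 3R,4R (C4' and C5' of the target).

**Step 3**
Reactants: 7 (3R,4R)-3,7-dimethylocta-1,6-dien-4-ol
Product: 8 [(3R,4R)-3,7-dimethylocta-1,6-dien-4-yl]oxy-tri(propan-2-yl)silane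
Conditions: TIPSOTf, 2,6-lutidine, CH2Cl2, −78 → 0 °C
Reagents that add atoms: triisopropylsilyl trifluoromethanesulfonate, CC(C)[Si](C(C)C)(C(C)C)OS(=O)(=O)C(F)(F)F
Why: Silyl triflate silylation of a hindered secondary alcohol; the TIPS ether tolerates the later Grignard, hydroxide and Lewis-acid steps and keeps this hydroxyl out of the final acetylation.

**Step 4**
Reactants: 8 [(3R,4R)-3,7-dimethylocta-1,6-dien-4-yl]oxy-tri(propan-2-yl)silane
Product: 10 [(3R,4R)-1-iodo-3,7-dimethyloct-6-en-4-yl]oxy-tri(propan-2-yl)silane, via alkylzirconocene chloride 9 (not isolated)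
Conditions: Cp2Zr(H)Cl, CH2Cl2, rt; then I2, 0 °C
Reagents that add atoms: iodine, [I][I]
Why: Schwartz hydrozirconation adds only to the monosubstituted alkene with zirconium at the terminal carbon, and iodinolysis of the C–Zr bond gives the primary iodide while the trisubstituted alkene is left alone.

**Step 5**
Reactants: 11 5-bromo-2-methylpent-2-ene; 12 but-2-yne-1,4-diol
Product: 15 (2E)-2-(4-methylpent-3-en-1-yl)but-2-ene-1,4-diol, via homoprenylmagnesium bromide 13 (not isolated), via cyclic alkenylmagnesium alkoxide 14 (not isolated)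
Conditions: 11, Mg, THF, rt; then 12 (1 equiv to 3.5 equiv of 13), CuI (10 mol %), THF, 0 °C → reflux; aq NH4Cl
Reagents that add atoms: none
Why: Copper-catalysed anti-carbomagnesiation of a propargylic alkoxide (Duboudin–Jousseaume type): the alkyl group adds anti to magnesium, which is held in a five-membered chelate by the neighbouring alkoxide, so after protonation the new chain is cis to the other CH2OH and the E geometry of the target's exocyclic alkene is fixed.

**Step 6**
Reactants: 15 (2E)-2-(4-methylpent-3-en-1-yl)but-2-ene-1,4-diol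
Product: 16 (2E)-2-(4-methylpent-3-en-1-yl)but-2-ene-1,4-diyl bis(2,2-dimethylpropanoate)
Conditions: PivCl, pyridine, DMAP (cat.), CH2Cl2, 0 °C → rt
Reagents that add atoms: pivaloyl chloride, CC(C)(C)C(Cl)=O
Why: Simple acylation; the two allylic pivalates deactivate the central alkene towards the next two oxidations and survive organomagnesium and copper reagents at low temperature.

**Step 7**
Reactants: 16 (2E)-2-(4-methylpent-3-en-1-yl)but-2-ene-1,4-diyl bis(2,2-dimethylpropanoate)
Product: 17 (2E)-2-[(3E)-5-hydroxy-4-methylpent-3-en-1-yl]but-2-ene-1,4-diyl bis(2,2-dimethylpropanoate)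
Conditions: SeO2 (0.5 equiv), t-BuOOH (2.5 equiv), salicylic acid (cat.), CH2Cl2, 0 °C → rt
Reagents that add atoms: tert-butyl hydroperoxide, CC(C)(C)OO (terminal oxygen source; the oxygen is passed on through selenium dioxide, O=[Se]=O)
Why: Sharpless SeO2/t-BuOOH allylic oxidation (ene reaction then [2,3]-shift) hydroxylates the E-methyl of the electron-rich isopropylidene group and gives the E-allylic alcohol, while the alkene flanked by two acyloxymethyl groups is too electron-poor to compete.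

**Step 8**
Reactants: 17 (2E)-2-[(3E)-5-hydroxy-4-methylpent-3-en-1-yl]but-2-ene-1,4-diyl bis(2,2-dimethylpropanoate)
Product: 18 (2E)-2-{2-[(2R,3R)-3-(hydroxymethyl)-3-methyloxiran-2-yl]ethyl}but-2-ene-1,4-diyl bis(2,2-dimethylpropanoate)
Conditions: Ti(OiPr)4 (10 mol %), D-(−)-diisopropyl tartrate (12 mol %), t-BuOOH, 4 Å molecular sieves, CH2Cl2, −25 °C
Reagents that add atoms: tert-butyl hydroperoxide, CC(C)(C)OO
Why: Sharpless–Katsuki asymmetric epoxidation acts only on the free allylic alcohol, and the D-(−)-tartrate gives the (2R,3R)-epoxide, which carries the absolute configuration of both future ring stereocentres.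

**Step 9**
Reactants: 18 (2E)-2-{2-[(2R,3R)-3-(hydroxymethyl)-3-methyloxiran-2-yl]ethyl}but-2-ene-1,4-diyl bis(2,2-dimethylpropanoate); 10 [(3R,4R)-1-iodo-3,7-dimethyloct-6-en-4-yl]oxy-tri(propan-2-yl)silane
Product: 21 (2E)-2-{2-[(2R,3R)-3-{(4R,5R)-4,8-dimethyl-5-[tri(propan-2-yl)silyloxy]non-7-en-1-yl}-3-methyloxiran-2-yl]ethyl}but-2-ene-1,4-diyl bis(2,2-dimethylpropanoate), via epoxy triflate 19 (not isolated), via side-chain Grignard reagent 20 (not isolated)
Conditions: 18, n-BuLi (1.0 equiv), Et2O, −78 °C; Tf2O, −78 °C; separately 10, Mg, Et2O, rt; then 20 (1.3 equiv), CuBr·SMe2 (10 mol %), −78 → −30 °C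
Reagents that add atoms: none
Why: Copper-catalysed sp3–sp3 coupling of a Grignard reagent with a primary alkyl triflate (Kochi-type) is faster at −78 °C than attack on the trisubstituted epoxide or the pivalates, and it forms the C1'–C2' bond without touching a stereocentre.

**Step 10**
Reactants: 21 (2E)-2-{2-[(2R,3R)-3-{(4R,5R)-4,8-dimethyl-5-[tri(propan-2-yl)silyloxy]non-7-en-1-yl}-3-methyloxiran-2-yl]ethyl}but-2-ene-1,4-diyl bis(2,2-dimethylpropanoate)
Product: 23 (2R,6R,7R)-2-[(2S,5E)-5-(2-hydroxyethylidene)oxan-2-yl]-6,10-dimethyl-7-[tri(propan-2-yl)silyloxy]undec-9-en-2-ol, via epoxy diol 22 (not isolated)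
Conditions: KOtBu (8 equiv), H2O (3 equiv), THF, 0 °C → rt; then 55 °C; aq NH4Cl
Reagents that add atoms: none
Why: Anhydrous-hydroxide ester cleavage (Gassman conditions) frees both alkoxides, and the one on the more substituted alkene carbon opens the epoxide in the 6-exo-tet mode at its less substituted carbon with inversion (oxane C2 becomes S), leaving the tertiary carbinol with retained R configuration; the 7-exo closure by the other alkoxide is slower.

**Step 11**
Reactants: 23 (2R,6R,7R)-2-[(2S,5E)-5-(2-hydroxyethylidene)oxan-2-yl]-6,10-dimethyl-7-[tri(propan-2-yl)silyloxy]undec-9-en-2-ol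
Product: 26 2-[(3E,6R,7S)-6-acetoxy-7-{(4R,5R)-4,8-dimethyl-5-[tri(propan-2-yl)silyloxy]non-7-en-1-yl}-7-methyloxepan-3-ylidene]ethyl acetate, via diacetate 24 (not isolated), via bicyclic oxonium acetate 25 (not isolated)
Conditions: Ac2O (6 equiv), Sc(OTf)3 (5 mol %), MeNO2/CH2Cl2, −25 °C, 1 h; then 0 → 20 °C; aq NaHCO3
Reagents that add atoms: acetic anhydride, CC(=O)OC(C)=O
Why: Proposed new method: a Lewis-acid-catalysed acetylative ring expansion (1,2-oxygen shift) of a 2-(tertiary carbinol)oxane to a 3-acetoxyoxepane, in which Sc(OTf)3/Ac2O first acetylates both hydroxyls (known) and then ionises only the tertiary acetate of 24 with backside participation of the ring oxygen to give the bicyclic oxonium acetate 25 (inversion at the carbinol carbon); acetate return at the tertiary carbon merely regenerates 24, whereas SN2 opening at the secondary ring carbon (inversion, with relief of three-ring strain that opening at the allylic OCH2 carbon would not give) forms 26, whose secondary acetate does not re-ionise, so 24 is drained into the oxepane and the 2S-oxane/2R-carbinol pair becomes C6 R and C7 S by double inversion; the closest known reaction type is the zinc acetate-mediated ring expansion of cyclic ethers bearing an exocyclic secondary sulfonate through the same kind of bicyclic oxonium ion, which has not been shown for a tertiary carboxylate leaving group under catalytic Lewis-acid turnover.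

**Step 12**
Reactants: 26 2-[(3E,6R,7S)-6-acetoxy-7-{(4R,5R)-4,8-dimethyl-5-[tri(propan-2-yl)silyloxy]non-7-en-1-yl}-7-methyloxepan-3-ylidene]ethyl acetate
Product: 27 2-[(3E,6R,7S)-6-acetoxy-7-[(4R,5R)-5-hydroxy-4,8-dimethylnon-7-en-1-yl]-7-methyloxepan-3-ylidene]ethyl acetate
Conditions: HF·pyridine, pyridine, THF, 0 °C → rt
Reagents that add atoms: none
Why: Buffered fluoride desilylation removes the TIPS group without cleaving or moving either acetate and without touching the alkenes or the stereocentres.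

**Compound list**
1 | 4-methylpent-3-en-1-ol | CC(C)=CCCO | starting material
2 | 4-methylpent-3-enal | CC(C)=CCC=O | intermediate
3 | (Z)-but-2-ene | C/C=C\C | starting material
4 | (Z)-but-2-en-1-ylpotassium | C/C=C\C[K] | intermediate
5 | (Z)-but-2-en-1-ylbis[(1R,2S,3R,5R)-2,6,6-trimethylbicyclo[3.1.1]heptan-3-yl]borane | C/C=C\CB([C@@H]1C[C@@H]2C[C@H]([C@H]1C)C2(C)C)[C@@H]1C[C@@H]2C[C@H]([C@H]1C)C2(C)C | intermediate
6 | (3R,4R)-3,7-dimethylocta-1,6-dien-4-yl diisopinocampheylborinate | C=C[C@@H](C)[C@H](OB([C@@H]1C[C@@H]2C[C@H]([C@H]1C)C2(C)C)[C@@H]1C[C@@H]2C[C@H]([C@H]1C)C2(C)C)CC=C(C)C | intermediate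
7 | (3R,4R)-3,7-dimethylocta-1,6-dien-4-ol | C=C[C@@H](C)[C@H](O)CC=C(C)C | intermediate
8 | [(3R,4R)-3,7-dimethylocta-1,6-dien-4-yl]oxy-tri(propan-2-yl)silane | C=C[C@@H](C)[C@H](O[Si](C(C)C)(C(C)C)C(C)C)CC=C(C)C | intermediate
9 | chlorobis(cyclopentadienyl){(3R,4R)-3,7-dimethyl-4-[tri(propan-2-yl)silyloxy]oct-6-en-1-yl}zirconium | Cl[Zr](CC[C@@H](C)[C@H](O[Si](C(C)C)(C(C)C)C(C)C)CC=C(C)C)(C1C=CC=C1)C1C=CC=C1 | intermediate
10 | [(3R,4R)-1-iodo-3,7-dimethyloct-6-en-4-yl]oxy-tri(propan-2-yl)silane | ICC[C@@H](C)[C@H](O[Si](C(C)C)(C(C)C)C(C)C)CC=C(C)C | intermediate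
11 | 5-bromo-2-methylpent-2-ene | CC(C)=CCCBr | starting material
12 | but-2-yne-1,4-diol | OCC#CCO | starting material
13 | (4-methylpent-3-en-1-yl)magnesium bromide | CC(C)=CCC[Mg]Br | intermediate
14 | cyclic alkenylmagnesium alkoxide (C-magnesiated adduct, five-membered C–Mg–O chelate, second alkoxide as OMgBr) | CC(C)=CCCC1=C(CO[Mg]Br)[Mg]OC1 | intermediate
15 | (2E)-2-(4-methylpent-3-en-1-yl)but-2-ene-1,4-diol | OC/C=C(/CO)CCC=C(C)C | intermediate
16 | (2E)-2-(4-methylpent-3-en-1-yl)but-2-ene-1,4-diyl bis(2,2-dimethylpropanoate) | CC(C)(C)C(=O)OC/C=C(/COC(=O)C(C)(C)C)CCC=C(C)C | intermediate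
17 | (2E)-2-[(3E)-5-hydroxy-4-methylpent-3-en-1-yl]but-2-ene-1,4-diyl bis(2,2-dimethylpropanoate) | CC(C)(C)C(=O)OC/C=C(/COC(=O)C(C)(C)C)CC/C=C(\C)CO | intermediate
18 | (2E)-2-{2-[(2R,3R)-3-(hydroxymethyl)-3-methyloxiran-2-yl]ethyl}but-2-ene-1,4-diyl bis(2,2-dimethylpropanoate) | CC(C)(C)C(=O)OC/C=C(/COC(=O)C(C)(C)C)CC[C@H]1O[C@]1(C)CO | intermediate
19 | trifluoromethanesulfonate of 18 (epoxy triflate) | CC(C)(C)C(=O)OC/C=C(/COC(=O)C(C)(C)C)CC[C@H]1O[C@]1(C)COS(=O)(=O)C(F)(F)F | intermediate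
20 | {(3R,4R)-3,7-dimethyl-4-[tri(propan-2-yl)silyloxy]oct-6-en-1-yl}magnesium iodide | I[Mg]CC[C@@H](C)[C@H](O[Si](C(C)C)(C(C)C)C(C)C)CC=C(C)C | intermediate
21 | (2E)-2-{2-[(2R,3R)-3-{(4R,5R)-4,8-dimethyl-5-[tri(propan-2-yl)silyloxy]non-7-en-1-yl}-3-methyloxiran-2-yl]ethyl}but-2-ene-1,4-diyl bis(2,2-dimethylpropanoate) | CC(C)(C)C(=O)OC/C=C(/COC(=O)C(C)(C)C)CC[C@H]1O[C@]1(C)CCC[C@@H](C)[C@H](O[Si](C(C)C)(C(C)C)C(C)C)CC=C(C)C | intermediate
22 | (2E)-2-{2-[(2R,3R)-3-{(4R,5R)-4,8-dimethyl-5-[tri(propan-2-yl)silyloxy]non-7-en-1-yl}-3-methyloxiran-2-yl]ethyl}but-2-ene-1,4-diol (formed as its potassium alkoxide) | OC/C=C(/CO)CC[C@H]1O[C@]1(C)CCC[C@@H](C)[C@H](O[Si](C(C)C)(C(C)C)C(C)C)CC=C(C)C | intermediate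
23 | (2R,6R,7R)-2-[(2S,5E)-5-(2-hydroxyethylidene)oxan-2-yl]-6,10-dimethyl-7-[tri(propan-2-yl)silyloxy]undec-9-en-2-ol | OC/C=C1\CC[C@@H]([C@](C)(O)CCC[C@@H](C)[C@H](O[Si](C(C)C)(C(C)C)C(C)C)CC=C(C)C)OC1 | intermediate
24 | 2-[(3E,6S)-6-{(2R,6R,7R)-2-acetoxy-6,10-dimethyl-7-[tri(propan-2-yl)silyloxy]undec-9-en-2-yl}oxan-3-ylidene]ethyl acetate | CC(=O)OC/C=C1\CC[C@@H]([C@](C)(OC(C)=O)CCC[C@@H](C)[C@H](O[Si](C(C)C)(C(C)C)C(C)C)CC=C(C)C)OC1 | intermediate
25 | 3-[(E)-2-acetoxyethylidene]-7-methyl-7-{(4R,5R)-4,8-dimethyl-5-[tri(propan-2-yl)silyloxy]non-7-en-1-yl}-1-oxoniabicyclo[4.1.0]heptane acetate (O-alkylated 6S,7S-epoxide) | CC(=O)OC/C=C1\CC[C@H]2[C@](C)(CCC[C@@H](C)[C@H](O[Si](C(C)C)(C(C)C)C(C)C)CC=C(C)C)[O+]2C1.CC(=O)[O-] | intermediate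
26 | 2-[(3E,6R,7S)-6-acetoxy-7-{(4R,5R)-4,8-dimethyl-5-[tri(propan-2-yl)silyloxy]non-7-en-1-yl}-7-methyloxepan-3-ylidene]ethyl acetate | CC(=O)OC/C=C1\CC[C@@H](OC(C)=O)[C@](C)(CCC[C@@H](C)[C@H](O[Si](C(C)C)(C(C)C)C(C)C)CC=C(C)C)OC1 | intermediate
27 | 2-[(3E,6R,7S)-6-acetoxy-7-[(4R,5R)-5-hydroxy-4,8-dimethylnon-7-en-1-yl]-7-methyloxepan-3-ylidene]ethyl acetate | CC(=O)OC/C=C1\CC[C@@H](OC(C)=O)[C@](C)(CCC[C@@H](C)[C@H](O)CC=C(C)C)OC1 | target

**Step count and risks**
Total steps: 12. Longest linear sequence: 8 steps (steps 5–12 from 11 and 12; the side-chain arm, steps 1–4 then 9–12, is equally long).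

Step 11 (the proposed ring expansion) is the most likely to fail. The tertiary centre may lose a proton (E1) instead of being captured, the allylic acetate may ionise, or the TIPS ether may be acetolysed. The fallback uses known chemistry and sets out from 21. Only the ester cleavage of step 10 is run (0–20 °C, no heating) and the epoxy diol 22 is isolated. Camphorsulfonic acid (10 mol %) in CH2Cl2 at 0 °C then opens the epoxide in the acid-catalysed 7-endo mode at its tertiary carbon with inversion to give the oxepane diol F1; oxane 23 is the separable 6-exo by-product. Acetylation of both hydroxyls (Ac2O, pyridine, DMAP) comes back to the route at 26.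

Step 9 is the second risk. Displacement at a primary carbon next to a fully substituted oxirane carbon is slowed, and attack on the epoxide or the pivalates may compete. The fallback sets out from 18 and 10. Dess–Martin oxidation of 18 gives the epoxy aldehyde F2, and 10 with PPh3 (MeCN, 80 °C) gives the phosphonium iodide F3. The ylide of F3 (NaHMDS, THF, −78 °C) and F2 give the Z-alkene F4 by Wittig olefination. Diimide (2-nitrobenzenesulfonyl hydrazide, Et3N, CH2Cl2, rt) saturates only this disubstituted alkene and comes back to the route at 21.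

Step 7 is the third risk. Conversion is usually moderate, the alcohol can over-oxidise to the enal, and the allylic CH2 groups may be attacked. The fallback sets out from 12. Copper-catalysed anti-carbomagnesiation with commercial but-3-enylmagnesium bromide (CuI, THF) gives the diol F5, and pivaloylation gives the bis-pivalate F6. Cross-metathesis of F6 with methacrolein (second-generation Hoveyda–Grubbs catalyst, CH2Cl2, 40 °C) gives the (E)-enal F7. Luche reduction (NaBH4, CeCl3·7H2O, MeOH, −40 °C) comes back to the route at 17.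

**Further compounds**
F1 | step 11 | 2-[(3E,6R,7S)-6-hydroxy-7-{(4R,5R)-4,8-dimethyl-5-[tri(propan-2-yl)silyloxy]non-7-en-1-yl}-7-methyloxepan-3-ylidene]ethanol | OC/C=C1\CC[C@@H](O)[C@](C)(CCC[C@@H](C)[C@H](O[Si](C(C)C)(C(C)C)C(C)C)CC=C(C)C)OC1
F2 | step 9 | (2E)-2-{2-[(2R,3S)-3-formyl-3-methyloxiran-2-yl]ethyl}but-2-ene-1,4-diyl bis(2,2-dimethylpropanoate) | CC(C)(C)C(=O)OC/C=C(/COC(=O)C(C)(C)C)CC[C@H]1O[C@]1(C)C=O
F3 | step 9 | {(3R,4R)-3,7-dimethyl-4-[tri(propan-2-yl)silyloxy]oct-6-en-1-yl}triphenylphosphonium iodide | c1ccccc1[P+](c1ccccc1)(c1ccccc1)CC[C@@H](C)[C@H](O[Si](C(C)C)(C(C)C)C(C)C)CC=C(C)C.[I-]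
F4 | step 9 | (2E)-2-{2-[(2R,3R)-3-{(1Z,4R,5R)-4,8-dimethyl-5-[tri(propan-2-yl)silyloxy]nona-1,7-dien-1-yl}-3-methyloxiran-2-yl]ethyl}but-2-ene-1,4-diyl bis(2,2-dimethylpropanoate) | CC(C)(C)C(=O)OC/C=C(/COC(=O)C(C)(C)C)CC[C@H]1O[C@]1(C)/C=C\C[C@@H](C)[C@H](O[Si](C(C)C)(C(C)C)C(C)C)CC=C(C)C
F5 | step 7 | (2E)-2-(but-3-en-1-yl)but-2-ene-1,4-diol | OC/C=C(/CO)CCC=C
F6 | step 7 | (2E)-2-(but-3-en-1-yl)but-2-ene-1,4-diyl bis(2,2-dimethylpropanoate) | CC(C)(C)C(=O)OC/C=C(/COC(=O)C(C)(C)C)CCC=C
F7 | step 7 | (2E)-2-[(3E)-4-methyl-5-oxopent-3-en-1-yl]but-2-ene-1,4-diyl bis(2,2-dimethylpropanoate) | CC(C)(C)C(=O)OC/C=C(/COC(=O)C(C)(C)C)CC/C=C(\C)C=O
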